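**Strategy.** Everything rests on cutting ring C of a flavan unit across O1–C2 and C3–C4. A base-mediated oxa-Michael/Henry/dehydration domino unites a ring-A salicylaldehyde, whose phenolic O1 and aldehyde carbon C4 are ortho on the pyrogallol ring, with a β-nitrostyrene that supplies C2 (bearing ring B) and C3 (nitro as masked oxygen), closing the pyran ring in one operation. The nitrochromene feeds both halves: reduction to the flavan-3-one, dynamic kinetic transfer hydrogenation to the (2R,3R)-cis-flavan-3-ol, then oxidation at benzylic C4 with water (3,4-trans half) or an internal carbonate (3,4-cis half), a Suzuki union at C6–C6' and hydrogenolysis.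

Key step: step 4

Remark on the chemistry: the target is read as a 6,6'-biflavan made of a (2R,3R,4R) all-cis unit and a (2R,3R,4S) 2,3-cis-3,4-trans unit. Nitrostyrene 5 is taken as a commercial building block. The C6–C6' axis carries only two ortho substituents and is treated as freely rotating.

**Step 1**
Reactants: 1 2,3,4-trihydroxybenzaldehyde
Product: 2 2,3,4-tris(benzyloxy)benzaldehyde
Conditions: BnBr, K2CO3, DMF, 60 °C
Reagents that add atoms: benzyl bromide, BrCc1ccccc1
Why: Exhaustive Williamson etherification of the three phenols; the benzyl ethers should survive every later step and leave by hydrogenolysis at the end.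

**Step 2**
Reactants: 2 2,3,4-tris(benzyloxy)benzaldehyde
Product: 3 3,4-bis(benzyloxy)-2-hydroxybenzaldehyde
Conditions: MgBr2·OEt2, toluene/Et2O, reflux; 1 M HCl work-up
Reagents that add atoms: none
Why: Magnesium chelated between the aldehyde oxygen and the ortho ether oxygen activates only that benzyl group for attack by bromide (chelation-controlled ortho-debenzylation), freeing the phenol that becomes O1.

**Step 3**
Reactants: 3 3,4-bis(benzyloxy)-2-hydroxybenzaldehyde
Product: 4 3,4-bis(benzyloxy)-5-bromo-2-hydroxybenzaldehyde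
Conditions: NBS, MeCN, 0 °C to rt
Reagents that add atoms: N-bromosuccinimide, BrN1C(=O)CCC1=O
Why: Electrophilic aromatic bromination should go para to the free phenol and ortho to the 4-benzyloxy group, the only doubly activated open position, which becomes C6.

**Step 4**
Reactants: 4 3,4-bis(benzyloxy)-5-bromo-2-hydroxybenzaldehyde; 5 (E)-1-(benzyloxy)-4-(2-nitrovinyl)benzene
Product: 7 rac-7,8-bis(benzyloxy)-2-[4-(benzyloxy)phenyl]-6-bromo-3-nitro-2H-chromene, via nitro-aldol adduct 6 (not isolated)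
Conditions: DABCO (0.5 equiv), MeCN, 60 °C
Reagents that add atoms: none
Why: DABCO deprotonates the phenol of 4, the phenoxide O1 adds to the benzylic β-carbon (C2) of nitroalkene 5 (oxa-Michael addition), the nitronate carbon C3 then adds to the ortho aldehyde carbon C4 (intramolecular Henry reaction) to give 6, and E1cB loss of water gives the conjugated nitrochromene 7. The closest known reaction type is the tandem oxa-Michael–Henry–dehydration synthesis of 2-aryl-3-nitro-2H-chromenes from salicylaldehydes and β-nitrostyrenes. The pyran ring closes in the C3–C4 bond-forming event, a 6-exo-trig attack of the nitronate on the aldehyde. C2 is the only stereocentre left in 7 and is formed racemic on purpose, because it becomes epimerisable in ketone 8 and is set together with C3 in step 6. The step needs O-attack of the ambident phenoxide and union of O1 with C2 and of C3 with C4; the polarisation of the nitroalkene (only the β-carbon is electrophilic, only the α-carbon becomes nucleophilic) secures this, and the irreversible dehydration drains the reversible Michael and Henry equilibria.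

**Step 5**
Reactants: 7 rac-7,8-bis(benzyloxy)-2-[4-(benzyloxy)phenyl]-6-bromo-3-nitro-2H-chromene
Product: 8 rac-7,8-bis(benzyloxy)-2-[4-(benzyloxy)phenyl]-6-bromochroman-3-one
Conditions: Fe powder, AcOH/H2O, 80 °C
Reagents that add atoms: water, O
Why: Dissolving-metal reduction of the conjugated nitroalkene to the enamine/imine and hydrolysis in the aqueous acid (reductive Nef-type conversion of a nitroalkene into a ketone) should give the flavan-3-one; aryl bromide and benzyl ethers are inert to iron in acetic acid.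

**Step 6**
Reactants: 8 rac-7,8-bis(benzyloxy)-2-[4-(benzyloxy)phenyl]-6-bromochroman-3-one
Product: 9 (2R,3R)-7,8-bis(benzyloxy)-2-[4-(benzyloxy)phenyl]-6-bromochroman-3-ol (2,3-cis)
Conditions: RuCl(p-cymene)[(R,R)-TsDPEN] (2 mol%), HCO2H/Et3N (1:1), CH2Cl2, 35 °C
Reagents that add atoms: none
Why: Asymmetric transfer hydrogenation under dynamic kinetic resolution, as known for 2-aryl cyclic ketones: C2–H (benzylic, alpha to the ketone and to O1) should enolise quickly in the amine-rich medium, the catalyst should reduce the (2R)-ketone faster and deliver hydride anti to the 2-aryl group, so C3 is set by the catalyst and C2 by the resolution, cis to the new hydroxyl; the (R,R) ligand is assigned by analogy and the antipodal catalyst would be taken if the sense proved opposite.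

**Step 7**
Reactants: 9 (2R,3R)-7,8-bis(benzyloxy)-2-[4-(benzyloxy)phenyl]-6-bromochroman-3-ol
Product: 10 (2R,3R,4S)-7,8-bis(benzyloxy)-2-[4-(benzyloxy)phenyl]-6-bromochromane-3,4-diol (2,3-cis-3,4-trans)
Conditions: DDQ, CH2Cl2/H2O, 0 °C to rt
Reagents that add atoms: water, O
Why: DDQ should abstract hydride from C4, whose cation is stabilised by O1 and the 7-benzyloxy group of ring A, and water should add anti to the pseudo-axial C3 hydroxyl, as in the known 4β-oxygenation of 2,3-cis-flavan-3-ol ethers, which sets C4 as S.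

**Step 8**
Reactants: 9 (2R,3R)-7,8-bis(benzyloxy)-2-[4-(benzyloxy)phenyl]-6-bromochroman-3-ol
Product: 11 (2R,3R)-7,8-bis(benzyloxy)-2-[4-(benzyloxy)phenyl]-6-bromochroman-3-yl tert-butyl carbonate
Conditions: Boc2O, DMAP, CH2Cl2, rt
Reagents that add atoms: di-tert-butyl dicarbonate, CC(C)(C)OC(=O)OC(=O)OC(C)(C)C
Why: DMAP-catalysed acylation of the only free hydroxyl; no stereocentre is touched.

**Step 9**
Reactants: 11 (2R,3R)-7,8-bis(benzyloxy)-2-[4-(benzyloxy)phenyl]-6-bromochroman-3-yl tert-butyl carbonate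
Product: 13 (2R,3R,4R)-7,8-bis(benzyloxy)-2-[4-(benzyloxy)phenyl]-6-bromochromane-3,4-diol (all-cis), via cyclic carbonate 12 (not isolated)
Conditions: DDQ, 4 Å molecular sieves, CH2Cl2, 0 °C to rt; filter; then K2CO3 (cat.), MeOH, rt
Reagents that add atoms: none
Why: The same DDQ hydride abstraction at C4, now without an external nucleophile, should let the carbonyl oxygen of the neighbouring 3-O-Boc group capture the cation on its own face (neighbouring-group participation; the five-membered ring can only be cis-fused), tert-butyl leaves as isobutene, and methanolysis of carbonate 12 frees the 3,4-cis diol with C4 as R.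

**Step 10**
Reactants: 10 (2R,3R,4S)-7,8-bis(benzyloxy)-2-[4-(benzyloxy)phenyl]-6-bromochromane-3,4-diol; 13 (2R,3R,4R)-7,8-bis(benzyloxy)-2-[4-(benzyloxy)phenyl]-6-bromochromane-3,4-diol
Product: 15 (2R,2'R,3R,3'R,4R,4'S)-7,7',8,8'-tetrakis(benzyloxy)-2,2'-bis[4-(benzyloxy)phenyl]-[6,6'-bichromane]-3,3',4,4'-tetraol, via pinacol boronate 14 (not isolated)
Conditions: 10, B2pin2, Pd(dppf)Cl2 (5 mol%), KOAc, 1,4-dioxane, 90 °C; then 13, K3PO4 (aq), 90 °C
Reagents that add atoms: bis(pinacolato)diboron, CC1(C)OB(OC1(C)C)B1OC(C)(C)C(C)(C)O1 (its atoms stay in 14 only, none in 15)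
Why: Miyaura borylation of the trans-diol bromide followed in the same flask by Suzuki–Miyaura coupling with the cis-diol bromide should form the C6–C6' bond; free secondary alcohols are tolerated and the basic medium does not ionise C4.

**Step 11**
Reactants: 15 (2R,2'R,3R,3'R,4R,4'S)-7,7',8,8'-tetrakis(benzyloxy)-2,2'-bis[4-(benzyloxy)phenyl]-[6,6'-bichromane]-3,3',4,4'-tetraol
Product: 16 (2R,2'R,3R,3'R,4R,4'S)-2,2'-bis(4-hydroxyphenyl)-[6,6'-bichromane]-3,3',4,4',7,7',8,8'-octaol (target)
Conditions: H2 (1 atm), Pd(OH)2/C, THF/MeOH, rt, acid-free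
Reagents that add atoms: none
Why: Hydrogenolysis of the six aryl benzyl ethers under neutral conditions, where the free benzylic C4 alcohols and the C2–O1 bonds should be retained, releases the octaol without touching a stereocentre.

**Compound list**
1 | 2,3,4-trihydroxybenzaldehyde | O=Cc1ccc(O)c(O)c1O | starting material
2 | 2,3,4-tris(benzyloxy)benzaldehyde | O=Cc1ccc(OCc2ccccc2)c(OCc2ccccc2)c1OCc1ccccc1 | intermediate
3 | 3,4-bis(benzyloxy)-2-hydroxybenzaldehyde | O=Cc1ccc(OCc2ccccc2)c(OCc2ccccc2)c1O | intermediate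
4 | 3,4-bis(benzyloxy)-5-bromo-2-hydroxybenzaldehyde | O=Cc1cc(Br)c(OCc2ccccc2)c(OCc2ccccc2)c1O | intermediate
5 | (E)-1-(benzyloxy)-4-(2-nitrovinyl)benzene | O=[N+]([O-])/C=C/c1ccc(OCc2ccccc2)cc1 | starting material
6 | 7,8-bis(benzyloxy)-2-[4-(benzyloxy)phenyl]-6-bromo-3-nitrochroman-4-ol (racemic diastereomer mixture, not isolated) | O=[N+]([O-])C1C(O)c2cc(Br)c(OCc3ccccc3)c(OCc3ccccc3)c2OC1c1ccc(OCc2ccccc2)cc1 | intermediate
7 | rac-7,8-bis(benzyloxy)-2-[4-(benzyloxy)phenyl]-6-bromo-3-nitro-2H-chromene | O=[N+]([O-])C1=Cc2cc(Br)c(OCc3ccccc3)c(OCc3ccccc3)c2OC1c1ccc(OCc2ccccc2)cc1 | intermediate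
8 | rac-7,8-bis(benzyloxy)-2-[4-(benzyloxy)phenyl]-6-bromochroman-3-one | O=C1Cc2cc(Br)c(OCc3ccccc3)c(OCc3ccccc3)c2OC1c1ccc(OCc2ccccc2)cc1 | intermediate
9 | (2R,3R)-7,8-bis(benzyloxy)-2-[4-(benzyloxy)phenyl]-6-bromochroman-3-ol | O[C@@H]1Cc2cc(Br)c(OCc3ccccc3)c(OCc3ccccc3)c2O[C@@H]1c1ccc(OCc2ccccc2)cc1 | intermediate
10 | (2R,3R,4S)-7,8-bis(benzyloxy)-2-[4-(benzyloxy)phenyl]-6-bromochromane-3,4-diol | O[C@@H]1[C@@H](O)c2cc(Br)c(OCc3ccccc3)c(OCc3ccccc3)c2O[C@@H]1c1ccc(OCc2ccccc2)cc1 | intermediate
11 | (2R,3R)-7,8-bis(benzyloxy)-2-[4-(benzyloxy)phenyl]-6-bromochroman-3-yl tert-butyl carbonate | CC(C)(C)OC(=O)O[C@@H]1Cc2cc(Br)c(OCc3ccccc3)c(OCc3ccccc3)c2O[C@@H]1c1ccc(OCc2ccccc2)cc1 | intermediate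
12 | 3,4-cis cyclic carbonate of diol 13 (all ring-C substituents cis, not isolated) | O=C3O[C@@H]1[C@H](O3)c2cc(Br)c(OCc4ccccc4)c(OCc4ccccc4)c2O[C@@H]1c1ccc(OCc2ccccc2)cc1 | intermediate
13 | (2R,3R,4R)-7,8-bis(benzyloxy)-2-[4-(benzyloxy)phenyl]-6-bromochromane-3,4-diol | O[C@@H]1[C@H](O)c2cc(Br)c(OCc3ccccc3)c(OCc3ccccc3)c2O[C@@H]1c1ccc(OCc2ccccc2)cc1 | intermediate
14 | (2R,3R,4S)-7,8-bis(benzyloxy)-2-[4-(benzyloxy)phenyl]-6-(4,4,5,5-tetramethyl-1,3,2-dioxaborolan-2-yl)chromane-3,4-diol (not isolated) | O[C@@H]1[C@@H](O)c2cc(B3OC(C)(C)C(C)(C)O3)c(OCc3ccccc3)c(OCc3ccccc3)c2O[C@@H]1c1ccc(OCc2ccccc2)cc1 | intermediate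
15 | (2R,2'R,3R,3'R,4R,4'S)-7,7',8,8'-tetrakis(benzyloxy)-2,2'-bis[4-(benzyloxy)phenyl]-[6,6'-bichromane]-3,3',4,4'-tetraol | C(c1ccccc1)Oc1ccc([C@H]2Oc3c(cc(-c4cc5c(c(OCc6ccccc6)c4OCc4ccccc4)O[C@H](c4ccc(OCc6ccccc6)cc4)[C@H](O)[C@H]5O)c(OCc4ccccc4)c3OCc3ccccc3)[C@@H](O)[C@H]2O)cc1 | intermediate
16 | (2R,2'R,3R,3'R,4R,4'S)-2,2'-bis(4-hydroxyphenyl)-[6,6'-bichromane]-3,3',4,4',7,7',8,8'-octaol | Oc1ccc([C@H]2Oc3c(cc(-c4cc5c(c(O)c4O)O[C@H](c4ccc(O)cc4)[C@H](O)[C@H]5O)c(O)c3O)[C@@H](O)[C@H]2O)cc1 | target

**Step count.** Total: 11 steps. Longest linear sequence: 10 steps (steps 1–6, 8, 9, 10, 11).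

**Steps most likely to fail**

Step 6. The catalyst may discriminate the two ketone enantiomers poorly, or epimerisation at C2 may be slower than reduction, so that the alcohol forms with low enantiomeric or cis/trans purity. Fallback, setting out from 8: reduction with LiBH(s-Bu)3 in THF at −78 °C should add hydride anti to the 2-aryl group and give the racemic 2,3-cis alcohol F1. Steglich esterification with (S)-O-methylmandelic acid (DCC, DMAP) gives two diastereomeric esters, which are separated by chromatography or crystallisation to give the (2R,3R)-configured ester F2. Methanolysis (K2CO3, MeOH) comes back to the route at 9.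

Step 7. Hydride abstraction may occur at C2 (benzylic to ring B) instead of C4, may be slow on the brominated 5-deoxy ring A, or may run on to the 4-ketone. Fallback, setting out from 9: Wohl–Ziegler bromination at C4 (NBS, dibenzoyl peroxide, PhCF3, 80 °C) should give the labile 4-bromide F3. It is solvolysed without purification (Ag2CO3, acetone/H2O), water again entering anti to the C3 hydroxyl, and the route is rejoined at 10.

Step 9. The C4 cation may be captured by the reduced quinone or by adventitious water (which would lead into the trans series) in competition with the carbonate oxygen, or the acidic hydroquinone may cleave the Boc group early. Fallback, setting out from 10: selective oxidation of the benzylic C4 alcohol (activated MnO2, CH2Cl2, rt) should give the 2,3-cis ketol F4. It is reduced at once (NaBH4, MeOH/THF, −40 °C), hydride adding anti to the pseudo-axial C3 hydroxyl to give the all-cis diol, and the route is rejoined at 13.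

**Further compounds**
F1 | step 6 | racemic 2,3-cis-7,8-bis(benzyloxy)-2-[4-(benzyloxy)phenyl]-6-bromochroman-3-ol (both enantiomers) | O[C@@H]1Cc2cc(Br)c(OCc3ccccc3)c(OCc3ccccc3)c2O[C@@H]1c1ccc(OCc2ccccc2)cc1.O[C@H]1Cc2cc(Br)c(OCc3ccccc3)c(OCc3ccccc3)c2O[C@H]1c1ccc(OCc2ccccc2)cc1
F2 | step 6 | (2R,3R)-7,8-bis(benzyloxy)-2-[4-(benzyloxy)phenyl]-6-bromochroman-3-yl (S)-2-methoxy-2-phenylacetate | CO[C@H](C(=O)O[C@@H]1Cc2cc(Br)c(OCc3ccccc3)c(OCc3ccccc3)c2O[C@@H]1c1ccc(OCc2ccccc2)cc1)c1ccccc1
F3 | step 7 | (2R,3S)-7,8-bis(benzyloxy)-2-[4-(benzyloxy)phenyl]-4,6-dibromochroman-3-ol (C4 epimer mixture, 2,3-cis) | O[C@@H]1C(Br)c2cc(Br)c(OCc3ccccc3)c(OCc3ccccc3)c2O[C@@H]1c1ccc(OCc2ccccc2)cc1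
F4 | step 9 | (2R,3S)-7,8-bis(benzyloxy)-2-[4-(benzyloxy)phenyl]-6-bromo-3-hydroxychroman-4-one (2,3-cis) | O[C@@H]1C(=O)c2cc(Br)c(OCc3ccccc3)c(OCc3ccccc3)c2O[C@@H]1c1ccc(OCc2ccccc2)cc1
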